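I am counting turnovers rather than percentages for your flasks.

| setting | south-east | south-west | Friday's | Thursday's | Saturday's | Tuesday's |
|---|---|---|---|---|---|---|
| left-handed substrate | 1 M | 2 M | 2.0 M | 2.0 M | 2.0 M | 2.0 M |
| right-handed substrate | 1 M | 2 M | 2.0 M | 2.0 M | 2.0 M | 2.0 M |
| gas | 200 mM (held) | 200 mM (held) | 200 mM (held) | 200 mM (held) | 200 mM (held) | 200 mM (held) |
| free catalyst | 140 mM | 140 mM | 140 mM | 140 mM | 140 mM | 140 mM |
| impurity | 46 mM | 92 mM | 46 mM | 46 mM | 46 mM | 46 mM |
| temperature | 5 °C | 25 °C |  | 25 °C | 10 °C | 40 °C |
| remark | run made earlier | run made earlier | at 40 °C until 6.0 h, from then on at 10 °C |  |  |  |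
| time |  |  | 8.0 h | 8.0 h | 8.0 h | 8.0 h |

- south-east (time / h: left-handed product / %, left-handed substrate / %): 1.33: 3.7, 46.0; 2.50: 6.0, 42.2; 5.00: 11.3, 39.1; 8.00: 18.9, 33.6; 15.0: 28.2, 21.4
- south-west (time / h: left-handed product / %, left-handed substrate / %): 1.33: 6.8, 42.8; 2.50: 11.2, 39.6; 4.00: 18.2, 36.4; 5.00: 20.0, 31.8; 6.00: 23.8, 30.2

(standard deviation of a reading: 1 percentage point)

- the best flask by amount of left-handed product, in percent of the left-handed substrate and right-handed substrate together charged; "all alike" if 1.5 percentage points covers them all (Friday's / Thursday's / Saturday's / Tuesday's / all alike)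
- amount of left-handed product at the end, in percent of the left-handed substrate and right-handed substrate together charged, Friday's
- amount of left-handed product at the end, in percent of the left-handed substrate and right-handed substrate together charged, Thursday's
- amount of left-handed product at the end, in percent of the left-handed substrate and right-handed substrate together charged, Saturday's
- amount of left-handed product at the end, in percent of the left-handed substrate and right-handed substrate together charged, Tuesday's

- free catalyst is single-handed; left-handed substrate and right-handed substrate are mirror images of each other, charged as a racemate, each of them at the stated concentration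
- at the start none of the gas is in solution

1. Let W be the catalyst the impurity leaves, taking one for one as my assumption: 94.0 mM in your flasks and 48.0 mM in the south-west run.

2. In your flasks N = 21.3, the turnover ceiling: left-handed substrate charged per working catalyst. With none crossing over from right-handed substrate, the left-handed substrate charged pays for N turnovers and no more.

3. The south-west run has its own ceiling, 41.7, and its reading at 6.00 h stands for 19.8 turnovers. If the gap to the ceiling closes exponentially, its starting pace is r = 4.49 /h.

4. Thursday's has the temperature and substrate charge of the south-west run, so I carry r over. Against N, my own reckoning gives Thursday's 40.8% of left-handed product.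

5. But the ceiling may leak. In the south-west readings, left-handed substrate plus left-handed product averages 2.2 percentage points above the left-handed substrate's share of the charge, more than that mean's scatter of 0.63 points. In the colder south-east run the excess is 0.08 points. I read a slow crossing from right-handed to left-handed substrate in the warm run.

6. Your forecast says Tuesday's: Friday's 48%, Thursday's 40.5%, Saturday's 22.7%, Tuesday's 49%, with high ends of 50% and 50% for the two hot flasks. It holds that “there is no racemization and no visible side loss”. Here I differ: I agree on Tuesday's, but I leave the hot flasks open above N.

Tuesday's ends best: Tuesday's 68.7%, Friday's 63.6%, Thursday's 44.1%, Saturday's 23.4%.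

    reagent + free catalyst + left-handed substrate → free catalyst + left-handed product (k = 0.00300 /M²/s, Ea = 45.0 kJ/mol)
    reagent + free catalyst + right-handed substrate → free catalyst + right-handed product (k = 7.70 × 10⁻⁴ /M²/s, Ea = 42.0 kJ/mol)
    gas ⇌ reagent, rate k3*(csat - [reagent]) (kL = 0.0240 /s)
    left-handed substrate ⇌ right-handed substrate (k = 3.10 × 10⁻⁵ /s, Ea = 99.0 kJ/mol)
    free catalyst + impurity → spent catalyst (k = 0.0220 /M/s, Ea = 49.0 kJ/mol)
    (constants at 25 °C)

Tuesday's delivers 29.2 turnovers per working catalyst, more than N = 21.3. On Friday's at 1.80 h the path to left-handed product uses reagent 3.3 times as fast as the path to right-handed product, and at 8.00 h 2.6 times, and Friday's ends with 63.6% of left-handed product against 18.7% of right-handed product. Friday's recipe with 0.078 M of impurity has W = 62.0 mM and a ceiling of 32.3, and its 54.2% is 35.0 turnovers.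

The data come from a simulation for an exercise; noise was put on by code.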